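**Retrosynthetic overview**

- The four MOM ethers and the C3 hydroxyl are removed from the target to reach a protected flavone; the C3 oxygen is added after ring closure by C3 lithiation, borylation and oxidation.
- Key disconnection: O1–C2 of pyranone ring C, formed by 6-endo oxa-Michael closure of an ortho-hydroxyaryl ynone. The strategy rests on the C1'–C2 bond flanked by prenyl groups at C2' and C6' of ring B: while C2–C3 is still a linear alkyne, that crowded aryl group is held away from the O1 phenoxide and the C4 carbonyl.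
- The ynone comes from C3–C4 bond formation between the lithium acetylide of a ring B arylalkyne and a ring A salicylaldehyde, then oxidation and desilylation. Only the C8a oxygen, beside the C8 prenyl, is set free, which fixes 8- against 6-prenyl.
- The prenyl groups enter as allyl groups (twofold Stille coupling on a 2,6-dibromide for ring B, ortho-Claisen shift from oxygen to C3 for ring A) and are converted by cross-metathesis with 2-methylbut-2-ene.
- Ring order: rings A and B are bought as benzaldehydes; ring C is the only ring formed.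

Key step: step 15

Remark: 2,4,6-trihydroxybenzaldehyde (formylated phloroglucinol) is taken as a purchased material; "prenyl" means 3-methylbut-2-en-1-yl; the propargylic alcohol of step 12 is racemic and its stereocentre is removed in step 13; the target has no stereocentre.

**Ring B alkyne**

Step 1
Reactants: 1 3,4-dihydroxybenzaldehyde; 2 chloromethyl methyl ether
Product: 3 3-hydroxy-4-(methoxymethoxy)benzaldehyde
Conditions: MOMCl (1.05 equiv), K2CO3 (1.1 equiv), acetone, 0 °C to rt
Reagents that add atoms: chloromethyl methyl ether (2), COCCl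
Why: The 4-hydroxyl, para to the formyl group, is the more acidic phenol, so one equivalent of weak base should form mainly its phenoxide and Williamson-type O-alkylation should protect O4 and leave O3 free.

Step 2
Reactants: 3 3-hydroxy-4-(methoxymethoxy)benzaldehyde; 4 N-bromosuccinimide
Product: 5 2,6-dibromo-3-hydroxy-4-(methoxymethoxy)benzaldehyde
Conditions: NBS (2.05 equiv), MeCN, 0 °C to rt, dark
Reagents that add atoms: N-bromosuccinimide (4), O=C1CCC(=O)N1Br
Why: Electrophilic aromatic bromination is directed by the free phenol to its ortho (C2) and para (C6) positions, whereas C5 is meta to the hydroxyl and only activated by the acetal oxygen, so two equivalents should give the 2,6-dibromide.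

Step 3
Reactants: 5 2,6-dibromo-3-hydroxy-4-(methoxymethoxy)benzaldehyde; 2 chloromethyl methyl ether
Product: 6 2,6-dibromo-3,4-bis(methoxymethoxy)benzaldehyde
Conditions: MOMCl, i-Pr2NEt, CH2Cl2, 0 °C to rt
Reagents that add atoms: chloromethyl methyl ether (2), COCCl
Why: Standard O-alkylation of an acidic phenol to its MOM ether, under which the aldehyde and the aryl bromides are inert.

Step 4
Reactants: 6 2,6-dibromo-3,4-bis(methoxymethoxy)benzaldehyde; 7 allyltributylstannane
Product: 8 2,6-diallyl-3,4-bis(methoxymethoxy)benzaldehyde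
Conditions: allylSnBu3 (2.6 equiv), Pd(PPh3)4 (10 mol %), DMF, 100 °C
Reagents that add atoms: allyltributylstannane (7), C=CC[Sn](CCCC)(CCCC)CCCC
Why: Twofold Stille cross-coupling, in which both C–Br bonds are ortho to the formyl group and so activated for oxidative addition, and the symmetrical allyl group avoids any linear-against-branched question.

Step 5
Reactants: 8 2,6-diallyl-3,4-bis(methoxymethoxy)benzaldehyde; 9 2-methylbut-2-ene
Product: 10 3,4-bis(methoxymethoxy)-2,6-diprenylbenzaldehyde
Conditions: second-generation Grubbs catalyst RuCl2(=CHPh)(PCy3)(H2IMes) (5 mol %), 2-methylbut-2-ene/CH2Cl2, 40 °C, sealed tube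
Reagents that add atoms: 2-methylbut-2-ene (9), CC=C(C)C
Why: Olefin cross-metathesis of a terminal allyl arene with excess 2-methylbut-2-ene is a standard way to a prenyl group, driven by loss of propene and tolerant of the aldehyde and the MOM ethers.

Step 6
Reactants: 10 3,4-bis(methoxymethoxy)-2,6-diprenylbenzaldehyde; 11 dimethyl (1-diazo-2-oxopropyl)phosphonate
Product: 12 1-ethynyl-3,4-bis(methoxymethoxy)-2,6-diprenylbenzene
Conditions: K2CO3, MeOH, 0 °C to rt
Reagents that add atoms: dimethyl (1-diazo-2-oxopropyl)phosphonate (11), COP(=O)(OC)C(=[N+]=[N-])C(C)=O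
Why: Ohira–Bestmann homologation, in which the diazomethylphosphonate anion released by methanolysis olefinates the aldehyde and the diazoalkene loses N2 with a 1,2-hydride shift to give the terminal alkyne under mild base that spares the MOM and prenyl groups.

**Ring A aldehyde**

Step 7
Reactants: 13 2,4,6-trihydroxybenzaldehyde; 2 chloromethyl methyl ether
Product: 14 2-hydroxy-4,6-bis(methoxymethoxy)benzaldehyde
Conditions: MOMCl (2.2 equiv), i-Pr2NEt, CH2Cl2, 0 °C to rt
Reagents that add atoms: chloromethyl methyl ether (2), COCCl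
Why: The para hydroxyl and one ortho hydroxyl are alkylated, while the second ortho hydroxyl stays hydrogen-bonded to the formyl group and resists amine-base alkylation, as is usual for phloroglucinol carbonyl compounds.

Step 8
Reactants: 14 2-hydroxy-4,6-bis(methoxymethoxy)benzaldehyde; 15 allyl bromide
Product: 16 2-(allyloxy)-4,6-bis(methoxymethoxy)benzaldehyde
Conditions: allyl bromide, K2CO3, DMF, 50 °C
Reagents that add atoms: allyl bromide (15), C=CCBr
Why: Williamson etherification of the remaining chelated phenol under the more forcing carbonate/DMF conditions.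

Step 9
Reactants: 16 2-(allyloxy)-4,6-bis(methoxymethoxy)benzaldehyde
Product: 17 3-allyl-2-hydroxy-4,6-bis(methoxymethoxy)benzaldehyde
Conditions: PhNEt2, 190 °C, sealed tube
Reagents that add atoms: none
Why: Aromatic Claisen rearrangement ([3,3]-sigmatropic shift), in which the allyl group can only move to C3, the one free ortho position, and enolisation returns the phenol beside the new C-allyl group, so the later O1/C8 relationship is fixed without ambiguity.

Step 10
Reactants: 17 3-allyl-2-hydroxy-4,6-bis(methoxymethoxy)benzaldehyde; 9 2-methylbut-2-ene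
Product: 18 2-hydroxy-4,6-bis(methoxymethoxy)-3-prenylbenzaldehyde
Conditions: second-generation Grubbs catalyst RuCl2(=CHPh)(PCy3)(H2IMes) (5 mol %), 2-methylbut-2-ene/CH2Cl2, 40 °C, sealed tube
Reagents that add atoms: 2-methylbut-2-ene (9), CC=C(C)C
Why: Olefin cross-metathesis converts the allyl group into a prenyl group with loss of propene, and ortho-allyl phenols are accepted substrates.

Step 11
Reactants: 18 2-hydroxy-4,6-bis(methoxymethoxy)-3-prenylbenzaldehyde; 19 tert-butyldimethylsilyl chloride
Product: 20 2-(tert-butyldimethylsilyloxy)-4,6-bis(methoxymethoxy)-3-prenylbenzaldehyde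
Conditions: TBSCl, imidazole, DMAP (cat.), DMF, 40 °C
Reagents that add atoms: tert-butyldimethylsilyl chloride (19), CC(C)(C)[Si](C)(C)Cl
Why: Silylation masks the phenol so that the acetylide of step 12 is not quenched and the benzylic alcohol formed there cannot eliminate to an ortho-quinone methide.

**Fragment union, ring closure and end game**

Step 12
Reactants: 12 1-ethynyl-3,4-bis(methoxymethoxy)-2,6-diprenylbenzene; 20 2-(tert-butyldimethylsilyloxy)-4,6-bis(methoxymethoxy)-3-prenylbenzaldehyde
Product: 22 racemic 1-[2-(tert-butyldimethylsilyloxy)-4,6-bis(methoxymethoxy)-3-prenylphenyl]-3-[3,4-bis(methoxymethoxy)-2,6-diprenylphenyl]prop-2-yn-1-ol, via ring B lithium acetylide 21 (not isolated)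
Conditions: 12, n-BuLi, THF, −78 °C; then 20, −78 °C; sat. aq. NH4Cl at −78 °C
Reagents that add atoms: none
Why: 1,2-Addition of a lithium acetylide to an aldehyde, in which the alkyne C–H is by far the most acidic site of 12, the cold quench limits silyl migration, and the new carbinol centre is formed racemic without consequence because step 13 oxidises it.

Step 13
Reactants: 22 racemic 1-[2-(tert-butyldimethylsilyloxy)-4,6-bis(methoxymethoxy)-3-prenylphenyl]-3-[3,4-bis(methoxymethoxy)-2,6-diprenylphenyl]prop-2-yn-1-ol
Product: 23 1-[2-(tert-butyldimethylsilyloxy)-4,6-bis(methoxymethoxy)-3-prenylphenyl]-3-[3,4-bis(methoxymethoxy)-2,6-diprenylphenyl]prop-2-yn-1-one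
Conditions: MnO2 (activated, excess), CH2Cl2, rt
Reagents that add atoms: none
Why: MnO2 oxidises benzylic propargylic alcohols selectively under neutral conditions that spare the prenyl alkenes, the silyl ether and the acid-sensitive electron-rich carbinol.

Step 14
Reactants: 23 1-[2-(tert-butyldimethylsilyloxy)-4,6-bis(methoxymethoxy)-3-prenylphenyl]-3-[3,4-bis(methoxymethoxy)-2,6-diprenylphenyl]prop-2-yn-1-one
Product: 24 1-[2-hydroxy-4,6-bis(methoxymethoxy)-3-prenylphenyl]-3-[3,4-bis(methoxymethoxy)-2,6-diprenylphenyl]prop-2-yn-1-one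
Conditions: Bu4NF, AcOH (buffer), THF, 0 °C
Reagents that add atoms: none
Why: Fluoride cleaves the aryl silyl ether, and the acetic acid buffer keeps the liberated phenol protonated so that ring closure is held back until the controlled conditions of step 15.

Step 15
Reactants: 24 1-[2-hydroxy-4,6-bis(methoxymethoxy)-3-prenylphenyl]-3-[3,4-bis(methoxymethoxy)-2,6-diprenylphenyl]prop-2-yn-1-one
Product: 25 5,7,3',4'-tetrakis(methoxymethoxy)-8,2',6'-triprenylflavone
Conditions: K2CO3 (anhydrous, 2 equiv), dry acetone, reflux
Reagents that add atoms: none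
Why: K2CO3 removes the proton of the chelated phenol (the future O1), and the phenoxide adds to the ynone β-carbon (the future C2) to give an allenolate that is protonated at C3, an intramolecular oxa-Michael addition of the kind long used to turn ortho-hydroxyaryl ynones into flavones. Ring C closes in the 6-endo-dig mode, and no stereocentre is formed. The step needs attack at the β-carbon (flavone) and not 5-exo attack at the α-carbon (aurone): the ynone is polarised towards the β-carbon, and in a dry aprotic solvent the 5-exo adduct, an unstabilised vinyl anion, should revert while the 6-endo adduct is an enolate-type anion. Because C2–C3 is still a linear alkyne, the two ortho prenyl groups of ring B lie well away from the incoming oxygen, and the aryl group turns perpendicular only after the ring exists. Only one phenol is free, so closure can place the ring A prenyl group at C8 alone.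

Step 16
Reactants: 25 5,7,3',4'-tetrakis(methoxymethoxy)-8,2',6'-triprenylflavone; 26 hydrogen peroxide
Product: 29 3-hydroxy-5,7,3',4'-tetrakis(methoxymethoxy)-8,2',6'-triprenylflavone, via 3-lithioflavone 27 (not isolated), via flavon-3-yl dimethyl boronate 28 (not isolated)
Conditions: LiN(i-Pr)2, THF, −78 °C; B(OMe)3, −78 to 0 °C; then 30% H2O2, aq. NaHCO3, 0 °C to rt
Reagents that add atoms: hydrogen peroxide (26), OO
Why: Carbonyl-assisted C3 deprotonation of a flavone with lithium diisopropylamide, borylation and oxidative C–B to C–O conversion is an established flavonol synthesis, and the hydroperoxide anion attacks boron and not the isolated prenyl alkenes.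

Step 17
Reactants: 29 3-hydroxy-5,7,3',4'-tetrakis(methoxymethoxy)-8,2',6'-triprenylflavone
Product: 30 petalostemumol G (3,5,7,3',4'-pentahydroxy-8,2',6'-triprenylflavone)
Conditions: 3 M aq. HCl, MeOH, 40 °C, argon
Reagents that add atoms: none
Why: Acid-catalysed acetal exchange with methanol removes all four MOM ethers as dimethoxymethane, and the mild temperature limits acid-promoted cyclisation of the ortho-prenyl phenols.

**Compound list**

1 | 3,4-dihydroxybenzaldehyde | O=Cc1ccc(O)c(O)c1 | starting material
2 | chloromethyl methyl ether | COCCl | starting material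
3 | 3-hydroxy-4-(methoxymethoxy)benzaldehyde | O=Cc1ccc(OCOC)c(O)c1 | intermediate
4 | N-bromosuccinimide | O=C1CCC(=O)N1Br | starting material
5 | 2,6-dibromo-3-hydroxy-4-(methoxymethoxy)benzaldehyde | O=Cc1c(Br)cc(OCOC)c(O)c1Br | intermediate
6 | 2,6-dibromo-3,4-bis(methoxymethoxy)benzaldehyde | O=Cc1c(Br)cc(OCOC)c(OCOC)c1Br | intermediate
7 | allyltributylstannane | C=CC[Sn](CCCC)(CCCC)CCCC | starting material
8 | 2,6-diallyl-3,4-bis(methoxymethoxy)benzaldehyde | O=Cc1c(CC=C)cc(OCOC)c(OCOC)c1CC=C | intermediate
9 | 2-methylbut-2-ene | CC=C(C)C | starting material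
10 | 3,4-bis(methoxymethoxy)-2,6-diprenylbenzaldehyde | O=Cc1c(CC=C(C)C)cc(OCOC)c(OCOC)c1CC=C(C)C | intermediate
11 | dimethyl (1-diazo-2-oxopropyl)phosphonate | COP(=O)(OC)C(=[N+]=[N-])C(C)=O | starting material
12 | 1-ethynyl-3,4-bis(methoxymethoxy)-2,6-diprenylbenzene | C#Cc1c(CC=C(C)C)cc(OCOC)c(OCOC)c1CC=C(C)C | intermediate
13 | 2,4,6-trihydroxybenzaldehyde | O=Cc1c(O)cc(O)cc1O | starting material
14 | 2-hydroxy-4,6-bis(methoxymethoxy)benzaldehyde | O=Cc1c(O)cc(OCOC)cc1OCOC | intermediate
15 | allyl bromide | C=CCBr | starting material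
16 | 2-(allyloxy)-4,6-bis(methoxymethoxy)benzaldehyde | O=Cc1c(OCC=C)cc(OCOC)cc1OCOC | intermediate
17 | 3-allyl-2-hydroxy-4,6-bis(methoxymethoxy)benzaldehyde | O=Cc1c(O)c(CC=C)c(OCOC)cc1OCOC | intermediate
18 | 2-hydroxy-4,6-bis(methoxymethoxy)-3-prenylbenzaldehyde | O=Cc1c(O)c(CC=C(C)C)c(OCOC)cc1OCOC | intermediate
19 | tert-butyldimethylsilyl chloride | CC(C)(C)[Si](C)(C)Cl | starting material
20 | 2-(tert-butyldimethylsilyloxy)-4,6-bis(methoxymethoxy)-3-prenylbenzaldehyde | O=Cc1c(O[Si](C)(C)C(C)(C)C)c(CC=C(C)C)c(OCOC)cc1OCOC | intermediate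
21 | ring B lithium acetylide (not isolated) | [Li]C#Cc1c(CC=C(C)C)cc(OCOC)c(OCOC)c1CC=C(C)C | intermediate
22 | racemic 1-[2-(tert-butyldimethylsilyloxy)-4,6-bis(methoxymethoxy)-3-prenylphenyl]-3-[3,4-bis(methoxymethoxy)-2,6-diprenylphenyl]prop-2-yn-1-ol | CC(C)=CCc1c(O[Si](C)(C)C(C)(C)C)c(C(O)C#Cc2c(CC=C(C)C)cc(OCOC)c(OCOC)c2CC=C(C)C)c(OCOC)cc1OCOC | intermediate
23 | 1-[2-(tert-butyldimethylsilyloxy)-4,6-bis(methoxymethoxy)-3-prenylphenyl]-3-[3,4-bis(methoxymethoxy)-2,6-diprenylphenyl]prop-2-yn-1-one | CC(C)=CCc1c(O[Si](C)(C)C(C)(C)C)c(C(=O)C#Cc2c(CC=C(C)C)cc(OCOC)c(OCOC)c2CC=C(C)C)c(OCOC)cc1OCOC | intermediate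
24 | 1-[2-hydroxy-4,6-bis(methoxymethoxy)-3-prenylphenyl]-3-[3,4-bis(methoxymethoxy)-2,6-diprenylphenyl]prop-2-yn-1-one | CC(C)=CCc1c(O)c(C(=O)C#Cc2c(CC=C(C)C)cc(OCOC)c(OCOC)c2CC=C(C)C)c(OCOC)cc1OCOC | intermediate
25 | 5,7,3',4'-tetrakis(methoxymethoxy)-8,2',6'-triprenylflavone | CC(C)=CCc1cc(OCOC)c(OCOC)c(CC=C(C)C)c1-c1cc(=O)c2c(OCOC)cc(OCOC)c(CC=C(C)C)c2o1 | intermediate
26 | hydrogen peroxide | OO | starting material
27 | 3-lithio-5,7,3',4'-tetrakis(methoxymethoxy)-8,2',6'-triprenylflavone (not isolated) | CC(C)=CCc1cc(OCOC)c(OCOC)c(CC=C(C)C)c1-c1oc2c(CC=C(C)C)c(OCOC)cc(OCOC)c2c(=O)c1[Li] | intermediate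
28 | dimethyl [5,7,3',4'-tetrakis(methoxymethoxy)-8,2',6'-triprenylflavon-3-yl]boronate (not isolated) | CC(C)=CCc1cc(OCOC)c(OCOC)c(CC=C(C)C)c1-c1oc2c(CC=C(C)C)c(OCOC)cc(OCOC)c2c(=O)c1B(OC)OC | intermediate
29 | 3-hydroxy-5,7,3',4'-tetrakis(methoxymethoxy)-8,2',6'-triprenylflavone | CC(C)=CCc1cc(OCOC)c(OCOC)c(CC=C(C)C)c1-c1oc2c(CC=C(C)C)c(OCOC)cc(OCOC)c2c(=O)c1O | intermediate
30 | petalostemumol G | CC(C)=CCc1cc(O)c(O)c(CC=C(C)C)c1-c1oc2c(CC=C(C)C)c(O)cc(O)c2c(=O)c1O | target

**Step count**

Total steps: 17. Longest linear sequence: 12 steps (steps 1–6, then steps 12–17).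

**Steps most likely to fail**

Step 15. The ring may close the 5-exo way, with the phenoxide adding to the α-carbon to give the aurone skeleton, or attack at the β-carbon may be slowed by the neighbouring di-ortho-substituted aryl group so that the ynone decays first. The fallback sets out from 24 and changes the order of bond formation. Diethylamine in ethanol at room temperature should add to the ynone by aza-Michael addition, which can only occur at the β-carbon, to give the (E)-3-(diethylamino)-3-aryl enone F1. On warming in ethanol the phenol should displace the amine at the same carbon by addition–elimination, and the route is rejoined at 25.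

Step 16. Proton removal may occur at a benzylic allylic CH2 of a prenyl group or at H6 between two MOM ethers instead of at C3, and the 3-lithio species may open ring C by expelling the O1 phenoxide, the reverse of step 15, before the borate captures it. The fallback sets out from 25 and uses a more covalent carbon–magnesium bond and direct oxygen transfer instead of borate chemistry. Treatment with (2,2,6,6-tetramethylpiperidin-1-yl)MgCl·LiCl in THF at −40 °C, held at the C4 carbonyl, should give the 3-(chloromagnesio)flavone F2. Bis(trimethylsilyl) peroxide should convert it into the 3-(trimethylsilyloxy)flavone F3, and aqueous work-up should remove the silyl group and rejoin the route at 29.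

Step 17. During the slow loss of the last acetal, protic acid may add the free C7 or C3' hydroxyl across the neighbouring prenyl alkene to form a chroman ring, or may hydrate an alkene. The fallback sets out from 29 and avoids Brønsted acid by transprotection. Me3SiOTf with 2,2'-bipyridyl in CH2Cl2 at 0 °C should transfer each MOM ether to a silyl ether and silylate the C3 hydroxyl as well, giving 3,5,7,3',4'-pentakis(trimethylsilyloxy)-8,2',6'-triprenylflavone F4. Neutral hydrolysis in aqueous methanol should then give 30.

**Further compounds**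

F1 | step 15 | (E)-3-(diethylamino)-1-[2-hydroxy-4,6-bis(methoxymethoxy)-3-prenylphenyl]-3-[3,4-bis(methoxymethoxy)-2,6-diprenylphenyl]prop-2-en-1-one | CCN(CC)/C(=C/C(=O)c1c(O)c(CC=C(C)C)c(OCOC)cc1OCOC)c1c(CC=C(C)C)cc(OCOC)c(OCOC)c1CC=C(C)C
F2 | step 16 | 3-(chloromagnesio)-5,7,3',4'-tetrakis(methoxymethoxy)-8,2',6'-triprenylflavone | CC(C)=CCc1cc(OCOC)c(OCOC)c(CC=C(C)C)c1-c1oc2c(CC=C(C)C)c(OCOC)cc(OCOC)c2c(=O)c1[Mg]Cl
F3 | step 16 | 5,7,3',4'-tetrakis(methoxymethoxy)-8,2',6'-triprenyl-3-(trimethylsilyloxy)flavone | CC(C)=CCc1cc(OCOC)c(OCOC)c(CC=C(C)C)c1-c1oc2c(CC=C(C)C)c(OCOC)cc(OCOC)c2c(=O)c1O[Si](C)(C)C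
F4 | step 17 | 3,5,7,3',4'-pentakis(trimethylsilyloxy)-8,2',6'-triprenylflavone | CC(C)=CCc1cc(O[Si](C)(C)C)c(O[Si](C)(C)C)c(CC=C(C)C)c1-c1oc2c(CC=C(C)C)c(O[Si](C)(C)C)cc(O[Si](C)(C)C)c2c(=O)c1O[Si](C)(C)C
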